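**Retrosynthetic overview**

1. The target comes from its 7-O-TIPS ether by fluoride desilylation. That ether is cut at C2–C1' into unprotected phloroglucinol and a 6-lavandulyl-chromone-3-carboxylic acid, joined by a catalytic enantioselective decarboxylative Friedel–Crafts conjugate addition in which the C3 carboxyl leaves as CO2 in the same flask.
2. Enabling feature: in the pyranone ring C2 is the β-carbon of the C4 ketone, and C3 is a CH2 in the target, so it can carry a carboxyl until the bond is made. The B ring is phloroglucinol, whose three ring C–H carbons are equivalent and each lies ortho/para to all three OH groups.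
3. The acid comes from Pinnick oxidation of the 3-formylchromone, which comes from a Negishi sp2–sp3 coupling of a 6-iodochromone with the zinc reagent of (R)-lavandulyl iodide (the side-chain stereocentre is bought with lavandulol).
4. The 6-iodide comes from 5-OH-directed iodination, after 7-O-silylation and debenzylation of the Vilsmeier–Haack product of bis-benzyl phloroacetophenone.
5. Ring order: A ring bought; pyranone ring closed first (step 1); B ring attached intact in the key step, which also sets C2.

Key step: step 8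

Assumption: enantiopure (R)-(−)-lavandulol and 2'-hydroxy-4',6'-bis(benzyloxy)acetophenone are taken as purchasable; the (R) descriptor of lavandulol becomes (S) in the aryl compounds only because the CIP ranking changes when CH2OH is replaced by CH2Ar.

**Route**

Step 1
Reactants: 1 1-[2,4-bis(benzyloxy)-6-hydroxyphenyl]ethan-1-one
Product: 3 5,7-bis(benzyloxy)-4-oxo-4H-chromene-3-carbaldehyde, via chromonylmethylene iminium chloride 2 (not isolated)
Conditions: POCl3 (4 equiv), DMF, 0 → 50 °C; then ice/H2O
Reagents that add atoms: N,N-dimethylformamide, CN(C)C=O (C2–H and the formyl carbon); water, O (formyl oxygen)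
Why: Vilsmeier–Haack reaction of an o-hydroxyacetophenone: the methyl group is formylated twice by the chloroiminium ion, the phenol closes the pyranone ring with loss of dimethylamine, and the remaining iminium 2 is hydrolysed on work-up; benzyl ethers tolerate the acidic medium and no stereocentre is formed.

Step 2
Reactants: 3 5,7-bis(benzyloxy)-4-oxo-4H-chromene-3-carbaldehyde
Product: 4 5,7-dihydroxy-4-oxo-4H-chromene-3-carbaldehyde
Conditions: BCl3 (5 equiv), pentamethylbenzene (6 equiv), CH2Cl2, −78 → −20 °C; then H2O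
Reagents that add atoms: none
Why: Lewis-acid debenzylation with pentamethylbenzene as benzyl-cation scavenger is used here because no alkene is present yet; the chelated 5-O-benzyl ether goes first, and the formyl group and pyranone are only complexed and are released on hydrolysis.

Step 3
Reactants: 4 5,7-dihydroxy-4-oxo-4H-chromene-3-carbaldehyde
Product: 5 5-hydroxy-4-oxo-7-[(triisopropylsilyl)oxy]-4H-chromene-3-carbaldehyde
Conditions: TIPSCl (1.1 equiv), Et3N (1.5 equiv), CH2Cl2/DMF, 0 °C → rt
Reagents that add atoms: triisopropylsilyl chloride, CC(C)[Si](Cl)(C(C)C)C(C)C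
Why: chemoselective O-silylation: the 7-OH is a vinylogous acid and reacts as its ammonium phenoxide, whereas the 5-OH is hydrogen-bonded to the C4 carbonyl and should stay free; the fluoride-labile TIPS group is the only protecting group carried to the end.

Step 4
Reactants: 5 5-hydroxy-4-oxo-7-[(triisopropylsilyl)oxy]-4H-chromene-3-carbaldehyde
Product: 6 5-hydroxy-6-iodo-4-oxo-7-[(triisopropylsilyl)oxy]-4H-chromene-3-carbaldehyde
Conditions: BnMe3N+ ICl2− (1.1 equiv), CaCO3, CH2Cl2/MeOH 5:2, rt, dark
Reagents that add atoms: benzyltrimethylammonium dichloroiodate, C[N+](C)(C)Cc1ccccc1.Cl[I-]Cl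
Why: electrophilic aromatic iodination directed ortho to the free, chelated 5-OH: with dichloroiodate/CaCO3, 5-hydroxy-7-alkoxy chromones and flavones are known to be iodinated at C6 and not at C8, and the electron-poor C2=C3 bond should not be attacked.

Step 5
Reactants: 7 (R)-lavandulol [(2R)-5-methyl-2-(prop-1-en-2-yl)hex-4-en-1-ol]
Product: 8 (R)-lavandulyl iodide [(2R)-1-iodo-5-methyl-2-(prop-1-en-2-yl)hex-4-ene]
Conditions: I2, PPh3, imidazole, CH2Cl2, 0 °C → rt
Reagents that add atoms: iodine, II
Why: Appel iodination of a primary alcohol (SN2 at CH2 through the alkoxyphosphonium ion); the stereocentre is β to the reacting carbon and is not touched, and the neutral conditions spare both alkenes.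

Step 6
Reactants: 6 5-hydroxy-6-iodo-4-oxo-7-[(triisopropylsilyl)oxy]-4H-chromene-3-carbaldehyde; 8 (R)-lavandulyl iodide
Product: 10 5-hydroxy-6-[(2S)-5-methyl-2-(prop-1-en-2-yl)hex-4-en-1-yl]-4-oxo-7-[(triisopropylsilyl)oxy]-4H-chromene-3-carbaldehyde, via (R)-lavandulylzinc iodide 9 (not isolated)
Conditions: 8, Zn dust (TMSCl/BrCH2CH2Br-activated), LiCl, THF, 40 °C; then 6, Pd(OAc)2 (3 mol%), SPhos (6 mol%), THF, 25 °C, slow addition of 9 (1.4 equiv)
Reagents that add atoms: none
Why: Negishi sp2–sp3 cross-coupling: zinc inserts into the primary C–I bond of 8 (the stereocentre is β to zinc and configurationally safe, and the homoallylic organometallic should not rearrange), and the Pd/SPhos catalyst should couple 9 with the doubly ortho-substituted aryl iodide faster than the alkylzinc halide is protonated by the hydrogen-bonded 5-OH or adds to the aldehyde.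

Step 7
Reactants: 10 5-hydroxy-6-[(2S)-5-methyl-2-(prop-1-en-2-yl)hex-4-en-1-yl]-4-oxo-7-[(triisopropylsilyl)oxy]-4H-chromene-3-carbaldehyde
Product: 11 5-hydroxy-6-[(2S)-5-methyl-2-(prop-1-en-2-yl)hex-4-en-1-yl]-4-oxo-7-[(triisopropylsilyl)oxy]-4H-chromene-3-carboxylic acid
Conditions: NaClO2 (1.5 equiv), 35% H2O2 (1.5 equiv), NaH2PO4, MeCN/H2O, 0 → 10 °C
Reagents that add atoms: sodium chlorite, [Na+].[O-]Cl=O
Why: Pinnick (chlorite) oxidation of the aldehyde to the acid, with H2O2 as hypochlorite scavenger so that neither the two alkenes nor the electron-rich C8–H position is chlorinated; the mildly acidic buffer should leave the silyl ether and the pyranone intact.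

Step 8
Reactants: 11 5-hydroxy-6-[(2S)-5-methyl-2-(prop-1-en-2-yl)hex-4-en-1-yl]-4-oxo-7-[(triisopropylsilyl)oxy]-4H-chromene-3-carboxylic acid; 12 phloroglucinol (benzene-1,3,5-triol)
Product: 14 (2S)-5-hydroxy-6-[(2S)-5-methyl-2-(prop-1-en-2-yl)hex-4-en-1-yl]-7-[(triisopropylsilyl)oxy]-2-(2,4,6-trihydroxyphenyl)-2,3-dihydro-4H-chromen-4-one, via C3-carboxyflavanone adduct 13 (not isolated)
Conditions: quinine-derived bifunctional squaramide (3,5-bis(trifluoromethyl)anilino squaramide of 9-amino-9-deoxy-epi-quinine, 10 mol%), 12 (3 equiv), THF/toluene 1:1, −20 → 25 °C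
Reagents that add atoms: none
Why: Proposed new method: the C2=C3 bond of 11 is doubly activated (C4 ketone and C3–CO2H, both hydrogen-bonded by the acid OH and the 5-OH); the quinuclidine nitrogen of the catalyst ion-pairs with the carboxylate and relays a phenolic OH of 12 while the squaramide NH groups hold the 1,3-dicarbonyl unit, so that an unsubstituted ring carbon of 12 adds as a π-nucleophile to C2 (Friedel–Crafts-type Michael addition), the dienone re-aromatises to β-keto acid 13, and 13 loses CO2 through the usual six-membered transition state to leave the C3 methylene ketone. The closest known reaction types are the bifunctional-amine-catalysed enantioselective decarboxylative Michael additions of C–H acids to chromone-3-carboxylic acids and the squaramide-catalysed Friedel–Crafts alkylation of phenols with doubly activated alkenes; new is their combination, with a phenol as the nucleophile on this acceptor class. No ring is closed: the pyranone ring is already in place and only the exocyclic C2–C1' bond is formed. C2 is the only new stereocentre and is set by the catalyst, which must deliver the arene to the Re face of C2 (2S); the quinine- or the pseudo-enantiomeric quinidine-derived squaramide is to be chosen accordingly on a model chromone acid, since the remote side-chain centre exerts no control. The step needs C- over O-alkylation (the soft enone carbon and the irreversible decarboxylation drain any reversible O-adduct), mono- over poly-alkylation (excess 12, whose three free ring carbons are equivalent so that no regiochemistry arises) and retention of the new C2 centre (low temperature and weak base, so that the enol left by decarboxylation is protonated at C3 instead of expelling the O1 phenoxide).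

Step 9
Reactants: 14 (2S)-5-hydroxy-6-[(2S)-5-methyl-2-(prop-1-en-2-yl)hex-4-en-1-yl]-7-[(triisopropylsilyl)oxy]-2-(2,4,6-trihydroxyphenyl)-2,3-dihydro-4H-chromen-4-one
Product: 15 (2S)-5,7-dihydroxy-6-[(2S)-5-methyl-2-(prop-1-en-2-yl)hex-4-en-1-yl]-2-(2,4,6-trihydroxyphenyl)-2,3-dihydro-4H-chromen-4-one
Conditions: HF·pyridine, pyridine, THF, 0 °C
Reagents that add atoms: none
Why: fluoride-mediated cleavage of the aryl silyl ether (a vinylogous silyl ester, hence very labile) under buffered, non-basic conditions, so that the acid- and base-sensitive O1–C2 stereocentre next to the phloroglucinol ring, the free phenols and both alkenes should remain untouched.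

**Compound list**

1 | 1-[2,4-bis(benzyloxy)-6-hydroxyphenyl]ethan-1-one | CC(=O)c1c(O)cc(OCc2ccccc2)cc1OCc1ccccc1 | starting material
2 | N-{[5,7-bis(benzyloxy)-4-oxo-4H-chromen-3-yl]methylidene}-N-methylmethanaminium chloride | C[N+](C)=CC1=COc2cc(OCc3ccccc3)cc(OCc3ccccc3)c2C1=O.[Cl-] | intermediate
3 | 5,7-bis(benzyloxy)-4-oxo-4H-chromene-3-carbaldehyde | O=CC1=COc2cc(OCc3ccccc3)cc(OCc3ccccc3)c2C1=O | intermediate
4 | 5,7-dihydroxy-4-oxo-4H-chromene-3-carbaldehyde | O=CC1=COc2cc(O)cc(O)c2C1=O | intermediate
5 | 5-hydroxy-4-oxo-7-[(triisopropylsilyl)oxy]-4H-chromene-3-carbaldehyde | O=CC1=COc2cc(O[Si](C(C)C)(C(C)C)C(C)C)cc(O)c2C1=O | intermediate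
6 | 5-hydroxy-6-iodo-4-oxo-7-[(triisopropylsilyl)oxy]-4H-chromene-3-carbaldehyde | O=CC1=COc2cc(O[Si](C(C)C)(C(C)C)C(C)C)c(I)c(O)c2C1=O | intermediate
7 | (R)-lavandulol, (2R)-5-methyl-2-(prop-1-en-2-yl)hex-4-en-1-ol | C=C(C)[C@@H](CC=C(C)C)CO | starting material
8 | (R)-lavandulyl iodide, (2R)-1-iodo-5-methyl-2-(prop-1-en-2-yl)hex-4-ene | C=C(C)[C@@H](CC=C(C)C)CI | intermediate
9 | (R)-lavandulylzinc iodide, [(2R)-5-methyl-2-(prop-1-en-2-yl)hex-4-en-1-yl]zinc iodide | C=C(C)[C@@H](CC=C(C)C)C[Zn]I | intermediate
10 | 5-hydroxy-6-[(2S)-5-methyl-2-(prop-1-en-2-yl)hex-4-en-1-yl]-4-oxo-7-[(triisopropylsilyl)oxy]-4H-chromene-3-carbaldehyde | C=C(C)[C@@H](CC=C(C)C)Cc1c(O[Si](C(C)C)(C(C)C)C(C)C)cc2c(c1O)C(=O)C(C=O)=CO2 | intermediate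
11 | 5-hydroxy-6-[(2S)-5-methyl-2-(prop-1-en-2-yl)hex-4-en-1-yl]-4-oxo-7-[(triisopropylsilyl)oxy]-4H-chromene-3-carboxylic acid | C=C(C)[C@@H](CC=C(C)C)Cc1c(O[Si](C(C)C)(C(C)C)C(C)C)cc2c(c1O)C(=O)C(C(=O)O)=CO2 | intermediate
12 | phloroglucinol, benzene-1,3,5-triol | Oc1cc(O)cc(O)c1 | starting material
13 | (2S)-5-hydroxy-6-[(2S)-5-methyl-2-(prop-1-en-2-yl)hex-4-en-1-yl]-4-oxo-7-[(triisopropylsilyl)oxy]-2-(2,4,6-trihydroxyphenyl)-3,4-dihydro-2H-chromene-3-carboxylic acid (C3 not defined, enolisable) | C=C(C)[C@@H](CC=C(C)C)Cc1c(O[Si](C(C)C)(C(C)C)C(C)C)cc2c(c1O)C(=O)C(C(=O)O)[C@@H](c1c(O)cc(O)cc1O)O2 | intermediate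
14 | (2S)-5-hydroxy-6-[(2S)-5-methyl-2-(prop-1-en-2-yl)hex-4-en-1-yl]-7-[(triisopropylsilyl)oxy]-2-(2,4,6-trihydroxyphenyl)-2,3-dihydro-4H-chromen-4-one | C=C(C)[C@@H](CC=C(C)C)Cc1c(O[Si](C(C)C)(C(C)C)C(C)C)cc2c(c1O)C(=O)C[C@@H](c1c(O)cc(O)cc1O)O2 | intermediate
15 | (2S)-5,7-dihydroxy-6-[(2S)-5-methyl-2-(prop-1-en-2-yl)hex-4-en-1-yl]-2-(2,4,6-trihydroxyphenyl)-2,3-dihydro-4H-chromen-4-one | C=C(C)[C@@H](CC=C(C)C)Cc1c(O)cc2c(c1O)C(=O)C[C@@H](c1c(O)cc(O)cc1O)O2 | target

**Step count and risks**

Total step count: 9. Longest linear sequence: 8 (steps 1–4 and 6–9); step 5 is the one-step side branch.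

Steps most likely to fail:

1. Step 8 (proposed new method). What may go wrong: the catalysed pathway may not outrun the uncatalysed addition or may give weak facial discrimination at C2, and the C2 configuration may erode through reversible opening of the O1–C2 bond. The fallback sets out from 11 and comes back at 14, using known chemistry. The union of 11 and 12 is run with an achiral tertiary amine (Et3N or DABCO, THF, rt), a base-promoted decarboxylative Michael addition to a chromone-3-carboxylic acid. It should give 14 together with its C2 epimer, (2R)-5-hydroxy-6-[(2S)-5-methyl-2-(prop-1-en-2-yl)hex-4-en-1-yl]-7-[(triisopropylsilyl)oxy]-2-(2,4,6-trihydroxyphenyl)-2,3-dihydro-4H-chromen-4-one F1. Because the side-chain centre is fixed, 14 and F1 are diastereomers and are to be separated by preparative HPLC. F1 is then re-equilibrated with 14 by brief treatment with a weak base (NaOAc, EtOH, 50 °C; ring opening to the 2'-hydroxychalcone and re-closure) and separated again.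

2. Step 6. What may go wrong: the alkylzinc reagent may add to the formyl-activated pyranone (at C2 or at CHO) or be protonated, while coupling at the doubly flanked C6 is slow. The fallback sets out from 6 and comes back at 10, with the aldehyde masked before the coupling. Compound 6 is treated with ethylene glycol and catalytic TsOH (benzene, Dean–Stark) to give 3-(1,3-dioxolan-2-yl)-5-hydroxy-6-iodo-7-[(triisopropylsilyl)oxy]-4H-chromen-4-one F2, a much weaker Michael acceptor. Negishi coupling of F2 with 9 under the conditions of step 6 should give 3-(1,3-dioxolan-2-yl)-5-hydroxy-6-[(2S)-5-methyl-2-(prop-1-en-2-yl)hex-4-en-1-yl]-7-[(triisopropylsilyl)oxy]-4H-chromen-4-one F3. Mild acetal hydrolysis (PPTS, acetone/H2O, 50 °C) then returns 10 without touching the alkenes.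

3. Step 4. What may go wrong: regiocontrol may be lost (attack at C8 or double iodination) because the bulky silyl ether shields C6, and the silyl ether may be methanolysed. The fallback sets out from 3 and comes back at 6, placing the iodine while O7 still carries the small benzyl group. Chelation-controlled mono-debenzylation of 3 (BCl3, 1.1 equiv, CH2Cl2, −78 °C) should give 7-(benzyloxy)-5-hydroxy-4-oxo-4H-chromene-3-carbaldehyde F4, the substrate type for which C6-iodination is on record. Iodination under the conditions of step 4 gives 7-(benzyloxy)-5-hydroxy-6-iodo-4-oxo-4H-chromene-3-carbaldehyde F5. The second benzyl group is removed with BCl3/pentamethylbenzene (−78 → −20 °C) to give 5,7-dihydroxy-6-iodo-4-oxo-4H-chromene-3-carbaldehyde F6. Silylation of the 7-OH as in step 3 (TIPSCl, Et3N) delivers 6.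

**Further compounds**

F1 | step 8 | (2R)-5-hydroxy-6-[(2S)-5-methyl-2-(prop-1-en-2-yl)hex-4-en-1-yl]-7-[(triisopropylsilyl)oxy]-2-(2,4,6-trihydroxyphenyl)-2,3-dihydro-4H-chromen-4-one | C=C(C)[C@@H](CC=C(C)C)Cc1c(O[Si](C(C)C)(C(C)C)C(C)C)cc2c(c1O)C(=O)C[C@H](c1c(O)cc(O)cc1O)O2
F2 | step 6 | 3-(1,3-dioxolan-2-yl)-5-hydroxy-6-iodo-7-[(triisopropylsilyl)oxy]-4H-chromen-4-one | O=C1C(C2OCCO2)=COc3cc(O[Si](C(C)C)(C(C)C)C(C)C)c(I)c(O)c13
F3 | step 6 | 3-(1,3-dioxolan-2-yl)-5-hydroxy-6-[(2S)-5-methyl-2-(prop-1-en-2-yl)hex-4-en-1-yl]-7-[(triisopropylsilyl)oxy]-4H-chromen-4-one | C=C(C)[C@@H](CC=C(C)C)Cc1c(O[Si](C(C)C)(C(C)C)C(C)C)cc2c(c1O)C(=O)C(C1OCCO1)=CO2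
F4 | step 4 | 7-(benzyloxy)-5-hydroxy-4-oxo-4H-chromene-3-carbaldehyde | O=CC1=COc2cc(OCc3ccccc3)cc(O)c2C1=O
F5 | step 4 | 7-(benzyloxy)-5-hydroxy-6-iodo-4-oxo-4H-chromene-3-carbaldehyde | O=CC1=COc2cc(OCc3ccccc3)c(I)c(O)c2C1=O
F6 | step 4 | 5,7-dihydroxy-6-iodo-4-oxo-4H-chromene-3-carbaldehyde | O=CC1=COc2cc(O)c(I)c(O)c2C1=O
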